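## Analysis of the target

Target 22 is built from two oxygen heterocycles joined by one methylene group. The first is a trans-2-aryl-3-(hydroxymethyl)-2,3-dihydrobenzofuran (O1, C2, C3, C3a to C7a; the benzo ring is ring B). The second is a 2′-aryl-3′-(hydroxymethyl)tetrahydrofuran (O1′, C2′ to C5′), whose C4′ carries the CH2 group bonded to C6 of ring B. Ring B is 1,2,3,5-tetrasubstituted: C3a lies between the two oxygen-bearing carbons C4 (OMe) and C7a (O1), and C6 is meta to both. The five stereocentres fall into two groups that cannot control each other: C2 (S) and C3 (R) are trans on the dihydrobenzofuran, while C2′ (R), C3′ (S) and C4′ (S) place the aryl group trans to CH2OH and CH2OH cis to the arylmethyl arm. Sensitive groups are the two phenols (4-hydroxy-3-methoxyphenyl on C2, 3-hydroxy-4-methoxyphenyl on C2′), the two primary alcohols and the two benzylic C–O bonds (C2–O1 and C2′–O1′), which ionise in acid and can be hydrogenolysed. The difficulty is threefold: each half needs its own absolute control, the two oxygens flanking C3a must be told apart, and the halves must be joined at an sp2–sp3 bond. The strategy rests on the C2–C3 bond: C2 is a benzylic ether carbon (bonded to O1 and the guaiacyl ring), and C3 is bonded to C3a and bears a carbon that can be an ester. That is the pattern produced when an aryl(ester)carbene on C3 inserts into a C–H bond of an ArCH2–O group on C7a.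

## Retrosynthetic reasoning

**22 back to 20 (no skeletal bond cut).** The phenols are masked as benzyl ethers (21). Both primary alcohols are traced to esters in 20: the methyl ester on C3, which the carbene chemistry needs anyway, and an acetate on the C3′ arm. One hydride step then liberates both alcohols, and hydrogenolysis of the aryl benzyl ethers is left for the end.

**20 to 11 and 18 (C6–CH2 bond).** This sp2–sp3 bond separates the two stereochemical domains, so each half can be made and checked on its own. The aryl bromide of 11 is inert in the carbene step. The alkyl partner is the zinc reagent 19, formed from iodide 18; the carbon bearing zinc is a CH2 group, so no stereocentre is at risk. The forward reaction is a Negishi coupling that must tolerate two esters.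

**11 to 9 (C2–C3 bond, the key disconnection).** Cutting C2–C3 opens the dihydrofuran ring and returns an achiral diazo ester 9. The carbene carbon becomes C3 and the OCH2 group of a benzyl ether on C7a becomes C2. This cut removes a ring and both stereocentres at once. The forward step must choose the benzylic OCH2 over the OCH3 on C4, set C2 by catalyst control and deliver trans. The trans requirement is met because C3 is alpha to an ester and can be equilibrated through its kinetic cis isomer 10.

**9 to 6 and 7.** The diazo group comes from the arylacetate 8 by diazo transfer. The ArO–CH2 bond of 8 is cut to phenol 6 and the catalogue benzylic alcohol 7; a Mitsunobu etherification joins them without base.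

**6 to 1.** The acetate side chain of 6 is a one-carbon homologue of an aldehyde (5 from 4). The two ring B oxygens are differentiated at the aldehyde stage, where the formyl group directs cleavage of a single methyl ether (3 from 2). A base-stable, acid-labile acetal (4) covers that phenol through the homologation and falls off in its acidic last stage. Both oxygens enter by displacement of the two fluorides of 1, which already carries the bromide para to the future C3a.

**18 to 15 (C3′–C4′ bond).** The tetrahydrofuran is opened between C3′ and C4′. A carbon radical at C3′, generated by reductive opening of the oxirane in 15, adds to the allyl ether; the resulting primary radical is captured by titanium as the bis-titanium species 16 and becomes the iodide 17 on iodination. This single step forms the ring, the hydroxymethyl group and the iodomethyl handle. C2′ controls both new centres, and the oxirane stereocentre is destroyed, so only C2′ has to be made enantiopure.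

**15 to 12.** The allyl ether 15 comes from epoxy alcohol 14. 14 is the fast-reacting product of a Sharpless kinetic resolution of the racemic allylic alcohol 13, which is the vinyl adduct of the catalogue aldehyde 12.

## Alternatives that were turned down

**Alternative 1: ring B built by a cyclobutenone–ynol ether benzannulation (Danheiser benzannulation).**
- Disconnection: ring B itself, at C3a–C7a and C4–C5 (C7–C7a forms in the electrocyclisation).
- Forward key step: heating cyclobutenone A2 (which already contains the tetrahydrofuran) with siloxyalkyne A3 (which contains C3 and C2 as an open chain). The sequence is ring opening to a vinylketene, [2+2] addition of the ynol ether, a second ring opening and a six-electron electrocyclisation. It would give phenol A1 with the free OH as the future O1 and the silyl ether as the future OMe.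
- For: the substitution pattern of ring B is written regiospecifically; the two oxygens are born different; both halves meet in the ring-forming event with no sp2–sp3 coupling. On these points it is stronger than the chosen route, which spends steps 2, 3 and 14 on them.
- Against: A2 requires several steps of ketene chemistry on the finished tetrahydrofuran. A3 needs two adjacent stereocentres set acyclically next to a sensitive ynol ether. The annulation runs hot on a substrate with three kinds of silyl ether. After A1, O1–C2 still has to be closed with inversion at an electron-rich benzylic carbon (risk of ionisation and scrambling), and the silyl ether exchanged for methyl.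
- Comparison: the chosen strategy creates C2 and C3 in one catalytic step from an achiral precursor and is several steps shorter.

**Alternative 2: aryl radical cyclisation ended by borylation.**
- Disconnection: C3a–C3.
- Forward key step: irradiating aryl iodide A5 with B2cat2 in dimethylacetamide to form the C3a radical, which adds 5-exo to the vinyl group of its (S)-1-arylallyl ether; the primary radical is borylated to give A4 after pinacol exchange.
- For: C2 comes from a resolved allylic alcohol, so its absolute configuration is more certain than under catalyst control; no metal is needed; the CH2–B group goes to CH2OH by oxidation alone. On these points it is as strong as or stronger than the chosen route.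
- Against: the trans/cis ratio is fixed kinetically, and C3 then has no acidifying group, so it cannot be corrected. The doubly activated O–CH hydrogen is 1,5 to the aryl radical, and its transfer would destroy C2. Making the ether from a hindered iodophenol and a benzylic, allylic secondary alcohol invites ionisation and allylic transposition. The tetrahydrofuran must be attached before the uncertain step.
- Comparison: the chosen strategy can equilibrate C3 to trans through the ester and meets the tetrahydrofuran fragment only after its risky step.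

**Alternative 3: oxidative radical annulation of a cyclohexanedione, ring B aromatised late.**
- Disconnection: C3a–C3 and O1–C2 together.
- Forward key step: Mn(OAc)3 oxidises dione A7 to its C2 radical, which adds to the alkene of the cinnamoyl sultam A8. Oxidation of the benzylic radical and capture by the enol oxygen would give A6.
- For: two bonds, the ring and both stereocentres form in one step from simple partners, trans is built in, and no diazo compound is needed. In bond economy of the key step it is stronger than the chosen route.
- Against: stoichiometric trivalent manganese in warm acetic acid meets an acid-labile 2-aryl tetrahydrofuran. Facial control by the auxiliary is uncertain. Ring B must then be dehydrogenated without aromatising the dihydrofuran to a benzofuran (which would erase C2 and C3), followed by O-methylation.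
- Comparison: the chosen strategy has ring B aromatic from the first step, uses a catalyst for stereocontrol and runs under mild conditions.

Key step: step 8

Assumption: the route is written for the enantiomer of Rh2(PTTL)4 that induces the 2S configuration at C2, with enantioselection expected by analogy with ortho-benzyloxy aryldiazoacetates that lack the second ortho substituent; both enantiomers of the complex are available (from tert-leucine).

## Route

Step 1
Reactants: 1 4-bromo-2,6-difluorobenzaldehyde
Product: 2 4-bromo-2,6-dimethoxybenzaldehyde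
Conditions: NaOMe (2.5 equiv), MeOH–THF, 65 °C
Reagents that add atoms: sodium methoxide, C[O-].[Na+]
Why: Nucleophilic aromatic substitution; both fluorides are ortho to the formyl group, which stabilises the anionic adducts, and fluoride leaves far faster than the para bromide, so the bromide should survive as the coupling handle.

Step 2
Reactants: 2 4-bromo-2,6-dimethoxybenzaldehyde
Product: 3 4-bromo-2-hydroxy-6-methoxybenzaldehyde
Conditions: BCl3 (1.2 equiv), CH2Cl2, −78 → 0 °C; aq. work-up
Reagents that add atoms: none
Why: Chelation-directed ether cleavage; BCl3 bridges the formyl oxygen and one ortho OMe and chloride removes that methyl group. The carbonyl oxygen is then held in the aryloxyboron chelate, so the second OMe should stay, and the two ring B oxygens are differentiated.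

Step 3
Reactants: 3 4-bromo-2-hydroxy-6-methoxybenzaldehyde
Product: 4 4-bromo-2-methoxy-6-(methoxymethoxy)benzaldehyde
Conditions: MeOCH2Cl, iPr2NEt, CH2Cl2, 0 °C → rt
Reagents that add atoms: chloromethyl methyl ether, COCCl
Why: O-alkylation of the phenol to a methoxymethyl acetal, which is stable to the base of step 4 and is removed by the acid of step 5 without a separate step.

Step 4
Reactants: 4 4-bromo-2-methoxy-6-(methoxymethoxy)benzaldehyde
Product: 5 5-bromo-1-methoxy-3-(methoxymethoxy)-2-[2-(methylsulfanyl)-2-(methylsulfinyl)ethenyl]benzene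
Conditions: MeS(O)CH2SMe, Triton B (cat.), THF, reflux
Reagents that add atoms: methyl (methylsulfanyl)methyl sulfoxide, CS(=O)CSC
Why: Knoevenagel-type condensation of the sulfinyl-stabilised carbanion with the non-enolisable aldehyde gives a ketene dithioacetal S-oxide, a masked arylacetic ester (one-carbon homologation).

Step 5
Reactants: 5 5-bromo-1-methoxy-3-(methoxymethoxy)-2-[2-(methylsulfanyl)-2-(methylsulfinyl)ethenyl]benzene
Product: 6 methyl 2-(4-bromo-2-hydroxy-6-methoxyphenyl)acetate
Conditions: HCl (from AcCl), MeOH, 0 °C → rt, then 45 °C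
Reagents that add atoms: methanol, CO
Why: Acid methanolysis of the ketene dithioacetal S-oxide (protonation at carbon, Pummerer-type loss of the sulfinyl group, addition of methanol) should give the methyl ester at low temperature. Warming then cleaves the methoxymethyl acetal; with methanol in large excess the open hydroxy ester is favoured over the lactone.

Step 6
Reactants: 6 methyl 2-(4-bromo-2-hydroxy-6-methoxyphenyl)acetate; 7 [4-(benzyloxy)-3-methoxyphenyl]methanol
Product: 8 methyl 2-[2-{[4-(benzyloxy)-3-methoxyphenyl]methoxy}-4-bromo-6-methoxyphenyl]acetate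
Conditions: PPh3, DIAD, THF, 0 °C → rt
Reagents that add atoms: none
Why: Mitsunobu etherification; the phenol is acidic enough to protonate the betaine and attacks the activated primary benzylic alcohol. The neutral medium avoids lactonisation of 6 and C-alkylation of the arylacetate.

Step 7
Reactants: 8 methyl 2-[2-{[4-(benzyloxy)-3-methoxyphenyl]methoxy}-4-bromo-6-methoxyphenyl]acetate
Product: 9 methyl 2-[2-{[4-(benzyloxy)-3-methoxyphenyl]methoxy}-4-bromo-6-methoxyphenyl]-2-diazoacetate
Conditions: p-ABSA, DBU, MeCN, 0 °C → rt
Reagents that add atoms: 4-acetamidobenzenesulfonyl azide, CC(=O)Nc1ccc(cc1)S(=O)(=O)N=[N+]=[N-]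
Why: Regitz diazo transfer; the enolate of the arylacetate attacks the terminal nitrogen of the sulfonyl azide and the sulfonamide leaves, as is standard for aryldiazoacetates.

Step 8
Reactants: 9 methyl 2-[2-{[4-(benzyloxy)-3-methoxyphenyl]methoxy}-4-bromo-6-methoxyphenyl]-2-diazoacetate
Product: 11 methyl (2S,3S)-2-[4-(benzyloxy)-3-methoxyphenyl]-6-bromo-4-methoxy-2,3-dihydro-1-benzofuran-3-carboxylate, via cis ester 10 (not isolated)
Conditions: Rh2(PTTL)4 (1 mol%) of the handedness required for 2S, toluene, −60 → 0 °C; then DBU, 40 °C
Reagents that add atoms: none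
Why: The dirhodium complex decomposes the diazo group of 9 with loss of N2 to a metal carbene carrying the aryl donor and the ester acceptor on the carbon attached to C3a; the C–H bond of the ArCH2–O group on C7a then adds across this carbon in one asynchronous three-centre step with hydride-shift character, which forms C2–C3. The closest known reaction type is the enantioselective intramolecular C–H insertion of aryldiazoacetates into ortho benzyloxy groups under chiral dirhodium carboxylates, which gives cis-2-aryl-2,3-dihydrobenzofuran-3-carboxylates. The dihydrofuran ring closes by 1,5-insertion (carbene carbon, C3a, C7a, O1, C2), the only ring size this tether allows. C2 is set by the chiral carboxylate ligands, which select one of the two enantiotopic hydrogens of the OCH2 group. C3 forms cis in the same event (10) and is then equilibrated by DBU through the ester enolate to the more stable trans isomer 11, which should leave C2 untouched. The step needs site selectivity against the primary C–H bonds of the OMe group on C4, which are also 1,5 to the carbene: the benzylic ether C–H is secondary and flanked by oxygen and by the electron-rich 4-benzyloxy-3-methoxyphenyl ring, so it stabilises the developing positive charge far better. Attack on either ether oxygen would require a four-membered ylide and is not expected, and the C6–Br bond is inert to the carbene.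

Step 9
Reactants: 12 3-(benzyloxy)-4-methoxybenzaldehyde
Product: 13 rac-1-[3-(benzyloxy)-4-methoxyphenyl]prop-2-en-1-ol
Conditions: CH2=CHMgBr, THF, −20 °C; aq. NH4Cl
Reagents that add atoms: vinylmagnesium bromide, C=C[Mg]Br
Why: Grignard addition to the aldehyde; the carbinol centre is formed racemic and is resolved in step 10.

Step 10
Reactants: 13 rac-1-[3-(benzyloxy)-4-methoxyphenyl]prop-2-en-1-ol
Product: 14 (S)-[3-(benzyloxy)-4-methoxyphenyl][(2R)-oxiran-2-yl]methanol
Conditions: Ti(OiPr)4 (10 mol%), L-(+)-DIPT (15 mol%), t-BuOOH (0.45 equiv), 4 Å MS, CH2Cl2, −20 °C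
Reagents that add atoms: tert-butyl hydroperoxide, CC(C)(C)OO
Why: Sharpless kinetic resolution; with the L-tartrate the (R)-enantiomer of 13 (the spatial analogue of the fast-reacting (S)-alkyl vinyl carbinols, since aryl outranks vinyl) is epoxidised much faster and gives the erythro epoxy alcohol, while the (S)-alcohol stays behind and is removed by chromatography. The carbinol carbon of 14 becomes C2′; the oxirane carbon is lost as a stereocentre in step 12, and at most half of 13 can be used.

Step 11
Reactants: 14 (S)-[3-(benzyloxy)-4-methoxyphenyl][(2R)-oxiran-2-yl]methanol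
Product: 15 (2R)-2-[(S)-[3-(benzyloxy)-4-methoxyphenyl](prop-2-en-1-yloxy)methyl]oxirane
Conditions: NaH, allyl bromide, Bu4NI (cat.), THF, 0 °C → rt
Reagents that add atoms: allyl bromide, C=CCBr
Why: Williamson etherification of the secondary alkoxide; in an aprotic solvent at 0 °C with a reactive allylic halide, O-alkylation is expected to outrun Payne migration of the oxirane.

Step 12
Reactants: 15 (2R)-2-[(S)-[3-(benzyloxy)-4-methoxyphenyl](prop-2-en-1-yloxy)methyl]oxirane
Product: 17 [(2R,3S,4S)-2-[3-(benzyloxy)-4-methoxyphenyl]-4-(iodomethyl)tetrahydrofuran-3-yl]methanol, via bis-titanated tetrahydrofuran 16 (not isolated)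
Conditions: Cp2TiCl2 (2.5 equiv), Zn dust, THF, rt (slow addition of the Cp2TiCl solution); then I2, 0 °C; cold dilute HCl
Reagents that add atoms: iodine, II
Why: Cp2TiCl (trivalent titanium) opens the oxirane by electron transfer at its more substituted C–O bond to give a secondary β-titanoxy radical, which closes 5-exo-trig onto the allyl group; a second Cp2TiCl captures the primary radical as an alkyltitanium, which iodine converts into the iodide (a known epoxy-olefin radical cyclisation with electrophilic quench). In the chair-like transition state the aryl group on C2′ sits pseudo-equatorial, which should place the CH2O–Ti group trans to it and cis to the new CH2 group, so C2′ sets C3′ and C4′ as 2R,3S,4S.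

Step 13
Reactants: 17 [(2R,3S,4S)-2-[3-(benzyloxy)-4-methoxyphenyl]-4-(iodomethyl)tetrahydrofuran-3-yl]methanol
Product: 18 [(2R,3S,4S)-2-[3-(benzyloxy)-4-methoxyphenyl]-4-(iodomethyl)tetrahydrofuran-3-yl]methyl acetate
Conditions: Ac2O, pyridine, DMAP (cat.), CH2Cl2, 0 °C
Reagents that add atoms: acetic anhydride, CC(=O)OC(C)=O
Why: Acylation of the primary alcohol; the acetate removes the acidic proton before zinc insertion, blocks cyclisation of the cis iodo alcohol to a bicyclic ether, and is later cleaved by the hydride that reduces the C3 ester.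

Step 14
Reactants: 18 [(2R,3S,4S)-2-[3-(benzyloxy)-4-methoxyphenyl]-4-(iodomethyl)tetrahydrofuran-3-yl]methyl acetate; 11 methyl (2S,3S)-2-[4-(benzyloxy)-3-methoxyphenyl]-6-bromo-4-methoxy-2,3-dihydro-1-benzofuran-3-carboxylate
Product: 20 methyl (2S,3S)-6-{[(3S,4S,5R)-4-(acetoxymethyl)-5-[3-(benzyloxy)-4-methoxyphenyl]oxolan-3-yl]methyl}-2-[4-(benzyloxy)-3-methoxyphenyl]-4-methoxy-2,3-dihydro-1-benzofuran-3-carboxylate, via alkylzinc iodide 19 (not isolated)
Conditions: Zn dust (Me3SiCl, BrCH2CH2Br activation), LiCl, THF, 40 °C; then 11, Pd(OAc)2 (2 mol%), SPhos (4 mol%), THF, 50 °C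
Reagents that add atoms: none
Why: Negishi coupling; zinc inserts into the primary C–I bond, zerovalent palladium adds to the C6–Br bond, and the alkylzinc iodide transmetalates. The bulky biarylphosphine should favour reductive elimination over β-hydride elimination. Both esters tolerate the organozinc, and no stereocentre is involved because the metalated carbon is a CH2 group.

Step 15
Reactants: 20 methyl (2S,3S)-6-{[(3S,4S,5R)-4-(acetoxymethyl)-5-[3-(benzyloxy)-4-methoxyphenyl]oxolan-3-yl]methyl}-2-[4-(benzyloxy)-3-methoxyphenyl]-4-methoxy-2,3-dihydro-1-benzofuran-3-carboxylate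
Product: 21 [(2S,3R)-2-[4-(benzyloxy)-3-methoxyphenyl]-6-{[(3S,4S,5R)-5-[3-(benzyloxy)-4-methoxyphenyl]-4-(hydroxymethyl)oxolan-3-yl]methyl}-4-methoxy-2,3-dihydro-1-benzofuran-3-yl]methanol
Conditions: LiAlH4, THF, 0 °C; aq. NaOH work-up
Reagents that add atoms: none
Why: Hydride reduction of the methyl ester to the C3 hydroxymethyl group and reductive cleavage of the acetate in one operation; benzyl ethers and all stereocentres are unaffected (the descriptor at C3 changes only through ligand priorities).

Step 16
Reactants: 21 [(2S,3R)-2-[4-(benzyloxy)-3-methoxyphenyl]-6-{[(3S,4S,5R)-5-[3-(benzyloxy)-4-methoxyphenyl]-4-(hydroxymethyl)oxolan-3-yl]methyl}-4-methoxy-2,3-dihydro-1-benzofuran-3-yl]methanol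
Product: 22 [(2S,3R)-2-(4-hydroxy-3-methoxyphenyl)-6-{[(3S,4S,5R)-5-(3-hydroxy-4-methoxyphenyl)-4-(hydroxymethyl)oxolan-3-yl]methyl}-4-methoxy-2,3-dihydro-1-benzofuran-3-yl]methanol (CNP0242386.1)
Conditions: H2 (1 atm), Pd/C (10% Pd), EtOAc–MeOH, rt
Reagents that add atoms: none
Why: Catalytic hydrogenolysis of the two aryl benzyl ethers, which should cleave much faster than the ring benzylic C–O bonds at C2 and C2′; the reaction is stopped as soon as debenzylation is complete.

## Compound list

1 | 4-bromo-2,6-difluorobenzaldehyde | O=Cc1c(F)cc(Br)cc1F | starting material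
2 | 4-bromo-2,6-dimethoxybenzaldehyde | COc1cc(Br)cc(OC)c1C=O | intermediate
3 | 4-bromo-2-hydroxy-6-methoxybenzaldehyde | COc1cc(Br)cc(O)c1C=O | intermediate
4 | 4-bromo-2-methoxy-6-(methoxymethoxy)benzaldehyde | COCOc1cc(Br)cc(OC)c1C=O | intermediate
5 | 5-bromo-1-methoxy-3-(methoxymethoxy)-2-[2-(methylsulfanyl)-2-(methylsulfinyl)ethenyl]benzene (alkene isomers, racemic at sulfur) | COCOc1cc(Br)cc(OC)c1C=C(SC)S(C)=O | intermediate
6 | methyl 2-(4-bromo-2-hydroxy-6-methoxyphenyl)acetate | COC(=O)Cc1c(O)cc(Br)cc1OC | intermediate
7 | [4-(benzyloxy)-3-methoxyphenyl]methanol | COc1cc(CO)ccc1OCc1ccccc1 | starting material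
8 | methyl 2-[2-{[4-(benzyloxy)-3-methoxyphenyl]methoxy}-4-bromo-6-methoxyphenyl]acetate | COC(=O)Cc1c(OC)cc(Br)cc1OCc1ccc(OCc2ccccc2)c(OC)c1 | intermediate
9 | methyl 2-[2-{[4-(benzyloxy)-3-methoxyphenyl]methoxy}-4-bromo-6-methoxyphenyl]-2-diazoacetate | COC(=O)C(=[N+]=[N-])c1c(OC)cc(Br)cc1OCc1ccc(OCc2ccccc2)c(OC)c1 | intermediate (precursor of the key step)
10 | methyl (2S,3R)-2-[4-(benzyloxy)-3-methoxyphenyl]-6-bromo-4-methoxy-2,3-dihydro-1-benzofuran-3-carboxylate (cis) | Brc1cc(OC)c2c(c1)O[C@H](c1ccc(OCc3ccccc3)c(OC)c1)[C@@H]2C(=O)OC | intermediate (not isolated)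
11 | methyl (2S,3S)-2-[4-(benzyloxy)-3-methoxyphenyl]-6-bromo-4-methoxy-2,3-dihydro-1-benzofuran-3-carboxylate (trans) | Brc1cc(OC)c2c(c1)O[C@H](c1ccc(OCc3ccccc3)c(OC)c1)[C@H]2C(=O)OC | intermediate (product of the key step)
12 | 3-(benzyloxy)-4-methoxybenzaldehyde | COc1ccc(C=O)cc1OCc1ccccc1 | starting material
13 | rac-1-[3-(benzyloxy)-4-methoxyphenyl]prop-2-en-1-ol | COc1ccc(C(O)C=C)cc1OCc1ccccc1 | intermediate
14 | (S)-[3-(benzyloxy)-4-methoxyphenyl][(2R)-oxiran-2-yl]methanol | COc1ccc([C@H](O)[C@H]2CO2)cc1OCc1ccccc1 | intermediate
15 | (2R)-2-[(S)-[3-(benzyloxy)-4-methoxyphenyl](prop-2-en-1-yloxy)methyl]oxirane | COc1ccc([C@H](OCC=C)[C@H]2CO2)cc1OCc1ccccc1 | intermediate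
16 | (2R,3S,4S)-2-[3-(benzyloxy)-4-methoxyphenyl]tetrahydrofuran with CH2O–Ti(Cl)Cp2 on C3 and CH2–Ti(Cl)Cp2 on C4 (cyclopentadienyl rings drawn sigma-bonded) | COc1ccc([C@@H]2OC[C@@H](C[Ti](Cl)(C3C=CC=C3)C3C=CC=C3)[C@H]2CO[Ti](Cl)(C2C=CC=C2)C2C=CC=C2)cc1OCc1ccccc1 | intermediate (not isolated)
17 | [(2R,3S,4S)-2-[3-(benzyloxy)-4-methoxyphenyl]-4-(iodomethyl)tetrahydrofuran-3-yl]methanol | COc1ccc([C@@H]2OC[C@@H](CI)[C@H]2CO)cc1OCc1ccccc1 | intermediate
18 | [(2R,3S,4S)-2-[3-(benzyloxy)-4-methoxyphenyl]-4-(iodomethyl)tetrahydrofuran-3-yl]methyl acetate | COc1ccc([C@@H]2OC[C@@H](CI)[C@H]2COC(C)=O)cc1OCc1ccccc1 | intermediate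
19 | {[(3S,4S,5R)-4-(acetoxymethyl)-5-[3-(benzyloxy)-4-methoxyphenyl]oxolan-3-yl]methyl}zinc iodide | COc1ccc([C@@H]2OC[C@@H](C[Zn]I)[C@H]2COC(C)=O)cc1OCc1ccccc1 | intermediate (not isolated)
20 | methyl (2S,3S)-6-{[(3S,4S,5R)-4-(acetoxymethyl)-5-[3-(benzyloxy)-4-methoxyphenyl]oxolan-3-yl]methyl}-2-[4-(benzyloxy)-3-methoxyphenyl]-4-methoxy-2,3-dihydro-1-benzofuran-3-carboxylate | COc1ccc([C@@H]2OC[C@@H](Cc3cc(OC)c4c(c3)O[C@H](c3ccc(OCc5ccccc5)c(OC)c3)[C@H]4C(=O)OC)[C@H]2COC(C)=O)cc1OCc1ccccc1 | intermediate
21 | [(2S,3R)-2-[4-(benzyloxy)-3-methoxyphenyl]-6-{[(3S,4S,5R)-5-[3-(benzyloxy)-4-methoxyphenyl]-4-(hydroxymethyl)oxolan-3-yl]methyl}-4-methoxy-2,3-dihydro-1-benzofuran-3-yl]methanol | COc1ccc([C@@H]2OC[C@@H](Cc3cc(OC)c4c(c3)O[C@H](c3ccc(OCc5ccccc5)c(OC)c3)[C@H]4CO)[C@H]2CO)cc1OCc1ccccc1 | intermediate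
22 | [(2S,3R)-2-(4-hydroxy-3-methoxyphenyl)-6-{[(3S,4S,5R)-5-(3-hydroxy-4-methoxyphenyl)-4-(hydroxymethyl)oxolan-3-yl]methyl}-4-methoxy-2,3-dihydro-1-benzofuran-3-yl]methanol | COc1ccc([C@@H]2OC[C@@H](Cc3cc(OC)c4c(c3)O[C@H](c3ccc(O)c(OC)c3)[C@H]4CO)[C@H]2CO)cc1O | target

## Step count and least certain steps

Total: 16 steps. Longest linear sequence: 11 steps (steps 1 to 8, then 14 to 16, from 1). The tetrahydrofuran branch has 5 steps (9 to 13) before the union.

**Step 8 (key step).**
- What may go wrong: loss of enantioselection. The carbene of 9 is flanked by two ortho substituents where the known substrates have one, so the aryl ring is twisted and the ligand pocket may distinguish the two OCH2 hydrogens less well. A second threat is erosion at C2 during the DBU stage, through reversible β-elimination of the C7a phenoxide from the ester enolate followed by re-closure.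
- Fallback: decompose 9 with achiral Rh2(OAc)4 (CH2Cl2, rt) and equilibrate with DBU. This keeps the insertion but gives up catalyst control, and gives 11 together with its enantiomer, methyl (2R,3R)-2-[4-(benzyloxy)-3-methoxyphenyl]-6-bromo-4-methoxy-2,3-dihydro-1-benzofuran-3-carboxylate F1, as the racemate. Preparative chromatography on a chiral stationary phase separates them, and the route is rejoined at 11.

**Step 12.**
- What may go wrong: incomplete capture of the cyclised primary radical by Cp2TiCl (hydrogen abstraction from THF would give a methyl group and no iodide); deoxygenation of the oxirane when the first radical is captured before ring closure; only moderate control of C3′ and C4′ with a plain allyl acceptor.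
- Fallback: from 14, O-alkylate with propargyl bromide (NaH, THF) to the propargyl ether (2R)-2-[(S)-[3-(benzyloxy)-4-methoxyphenyl](prop-2-yn-1-yloxy)methyl]oxirane F2. The same Cp2TiCl cyclisation, now onto the alkyne and ended by hydrogen abstraction, gives the exocyclic alkene [(2R,3S)-2-[3-(benzyloxy)-4-methoxyphenyl]-4-methylidenetetrahydrofuran-3-yl]methanol F3. Acetylation gives [(2R,3S)-2-[3-(benzyloxy)-4-methoxyphenyl]-4-methylidenetetrahydrofuran-3-yl]methyl acetate F4. Hydroboration with 9-BBN from the face away from the adjacent C3′ arm sets C4′ and gives the B-alkyl borane {(2R,3S,4S)-2-[3-(benzyloxy)-4-methoxyphenyl]-4-[(9-borabicyclo[3.3.1]nonan-9-yl)methyl]tetrahydrofuran-3-yl}methyl acetate F5. This is coupled directly with 11 in a B-alkyl Suzuki reaction (PdCl2(dppf), aq. K3PO4, THF–DMF, 60 °C), rejoining the route at 20.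

**Step 10.**
- What may go wrong: ionisation of the electron-rich benzylic, allylic alcohol at the Lewis acidic titanium centre (racemisation or 1,3-transposition to the cinnamyl alcohol), or titanium-promoted opening of the epoxy alcohol.
- Fallback: from 13, resolve without a Lewis acid by acylation with immobilised Candida antarctica lipase B and vinyl acetate, which should acylate the (R)-enantiomer to (R)-1-[3-(benzyloxy)-4-methoxyphenyl]prop-2-en-1-yl acetate F6. Methanolysis (K2CO3, MeOH) gives (R)-1-[3-(benzyloxy)-4-methoxyphenyl]prop-2-en-1-ol F7. Hydroxyl-directed epoxidation (VO(acac)2, t-BuOOH, CH2Cl2) gives 14, which is separated from its minor oxirane epimer (S)-[3-(benzyloxy)-4-methoxyphenyl][(2S)-oxiran-2-yl]methanol F8; F8 would serve equally well because the oxirane carbon becomes a radical. The route is rejoined at 14.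

**Step 7.**
- What may go wrong: slow or incomplete diazo transfer, because the CH2 group of 8 lies between two ortho substituents and its enolate cannot become coplanar with ring B, so DBU may deprotonate it poorly.
- Fallback: from 8, deprotonate irreversibly with LiN(SiMe3)2 (THF, −78 °C) and hydroxylate with 2-(phenylsulfonyl)-3-phenyloxaziridine to the α-hydroxy ester methyl 2-[2-{[4-(benzyloxy)-3-methoxyphenyl]methoxy}-4-bromo-6-methoxyphenyl]-2-hydroxyacetate F9. Oxidise with Dess–Martin periodinane to the aryl glyoxylate methyl 2-[2-{[4-(benzyloxy)-3-methoxyphenyl]methoxy}-4-bromo-6-methoxyphenyl]-2-oxoacetate F10. Condense with tosylhydrazide to the tosylhydrazone methyl 2-[2-{[4-(benzyloxy)-3-methoxyphenyl]methoxy}-4-bromo-6-methoxyphenyl]-2-[2-(4-methylbenzenesulfonyl)hydrazinylidene]acetate F11. Bamford–Stevens elimination with DBU then gives 9.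

**Step 16.**
- What may go wrong: over-reduction, that is hydrogenolytic opening of the benzylic C2–O1 bond of the dihydrobenzofuran (an aryl benzylic ether para to the freed phenol) or of C2′–O1′ once the benzyl ethers are gone.
- Fallback: from 21, remove the benzyl groups by Lewis-acid dealkylation instead of hydrogenolysis (BCl3 with pentamethylbenzene as cation scavenger, CH2Cl2, −78 °C, methanol quench), giving 22 directly. This fallback makes no new compound (F0).

## Further compounds

F1 | step 8 | methyl (2R,3R)-2-[4-(benzyloxy)-3-methoxyphenyl]-6-bromo-4-methoxy-2,3-dihydro-1-benzofuran-3-carboxylate (enantiomer of 11, formed with 11 as the racemate) | Brc1cc(OC)c2c(c1)O[C@@H](c1ccc(OCc3ccccc3)c(OC)c1)[C@@H]2C(=O)OC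
F2 | step 12 | (2R)-2-[(S)-[3-(benzyloxy)-4-methoxyphenyl](prop-2-yn-1-yloxy)methyl]oxirane | COc1ccc([C@H](OCC#C)[C@H]2CO2)cc1OCc1ccccc1
F3 | step 12 | [(2R,3S)-2-[3-(benzyloxy)-4-methoxyphenyl]-4-methylidenetetrahydrofuran-3-yl]methanol | COc1ccc([C@@H]2OCC(=C)[C@H]2CO)cc1OCc1ccccc1
F4 | step 12 | [(2R,3S)-2-[3-(benzyloxy)-4-methoxyphenyl]-4-methylidenetetrahydrofuran-3-yl]methyl acetate | COc1ccc([C@@H]2OCC(=C)[C@H]2COC(C)=O)cc1OCc1ccccc1
F5 | step 12 | {(2R,3S,4S)-2-[3-(benzyloxy)-4-methoxyphenyl]-4-[(9-borabicyclo[3.3.1]nonan-9-yl)methyl]tetrahydrofuran-3-yl}methyl acetate | COc1ccc([C@@H]2OC[C@@H](CB3C4CCCC3CCC4)[C@H]2COC(C)=O)cc1OCc1ccccc1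
F6 | step 10 | (R)-1-[3-(benzyloxy)-4-methoxyphenyl]prop-2-en-1-yl acetate | COc1ccc([C@H](OC(C)=O)C=C)cc1OCc1ccccc1
F7 | step 10 | (R)-1-[3-(benzyloxy)-4-methoxyphenyl]prop-2-en-1-ol | COc1ccc([C@H](O)C=C)cc1OCc1ccccc1
F8 | step 10 | (S)-[3-(benzyloxy)-4-methoxyphenyl][(2S)-oxiran-2-yl]methanol | COc1ccc([C@H](O)[C@@H]2CO2)cc1OCc1ccccc1
F9 | step 7 | methyl 2-[2-{[4-(benzyloxy)-3-methoxyphenyl]methoxy}-4-bromo-6-methoxyphenyl]-2-hydroxyacetate (racemic) | COC(=O)C(O)c1c(OC)cc(Br)cc1OCc1ccc(OCc2ccccc2)c(OC)c1
F10 | step 7 | methyl 2-[2-{[4-(benzyloxy)-3-methoxyphenyl]methoxy}-4-bromo-6-methoxyphenyl]-2-oxoacetate | COC(=O)C(=O)c1c(OC)cc(Br)cc1OCc1ccc(OCc2ccccc2)c(OC)c1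
F11 | step 7 | methyl 2-[2-{[4-(benzyloxy)-3-methoxyphenyl]methoxy}-4-bromo-6-methoxyphenyl]-2-[2-(4-methylbenzenesulfonyl)hydrazinylidene]acetate | COC(=O)C(=NNS(=O)(=O)c1ccc(C)cc1)c1c(OC)cc(Br)cc1OCc1ccc(OCc2ccccc2)c(OC)c1
F0 | step 16 | none | none
A1 | alternative 1 | ring B resorcinol mono-triisopropylsilyl ether carrying the tetrahydrofuran unit and the open C3–C2 chain (product of the benzannulation) | COc1ccc([C@@H]2OC[C@@H](Cc3cc(O[Si](C(C)C)(C(C)C)C(C)C)c([C@H](CO[Si](C)(C)C(C)(C)C)[C@@H](O[Si](CC)(CC)CC)c4ccc(OCc5ccccc5)c(OC)c4)c(O)c3)[C@H]2CO[Si](C)(C)C(C)(C)C)cc1OCc1ccccc1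
A2 | alternative 1 | 3-substituted cyclobut-2-en-1-one carrying the protected tetrahydrofuran unit | COc1ccc([C@@H]2OC[C@@H](CC3=CC(=O)C3)[C@H]2CO[Si](C)(C)C(C)(C)C)cc1OCc1ccccc1
A3 | alternative 1 | triisopropylsiloxyalkyne carrying the future C3 and C2 with their silyl ethers | CC(C)[Si](C(C)C)(C(C)C)OC#C[C@H](CO[Si](C)(C)C(C)(C)C)[C@@H](O[Si](CC)(CC)CC)c1ccc(OCc2ccccc2)c(OC)c1
A4 | alternative 2 | protected trans-dihydrobenzofuran with a pinacolboronate CH2 group on C3 (product of the radical cyclisation) | COc1ccc([C@@H]2OC[C@@H](Cc3cc(OC)c4c(c3)O[C@H](c3ccc(OCc5ccccc5)c(OC)c3)[C@H]4CB3OC(C)(C)C(C)(C)O3)[C@H]2CO[Si](C)(C)C(C)(C)C)cc1OCc1ccccc1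
A5 | alternative 2 | aryl iodide (iodine on C3a) with the (S)-1-arylallyl ether on C7a and the protected tetrahydrofuran unit on C6 | COc1ccc([C@@H]2OC[C@@H](Cc3cc(OC)c(I)c(c3)O[C@H](c3ccc(OCc4ccccc4)c(OC)c3)C=C)[C@H]2CO[Si](C)(C)C(C)(C)C)cc1OCc1ccccc1
A6 | alternative 3 | trans-2-aryl-3-(sultam carbonyl)-4-oxo-2,3,4,5,6,7-hexahydrobenzofuran, mixture at C6 (product of the oxidative annulation) | COc1ccc([C@@H]2OC[C@@H](CC3CC(=O)C4=C(C3)O[C@H](c3ccc(OCc5ccccc5)c(OC)c3)[C@H]4C(=O)N3[C@H]4C[C@@H]5CC[C@@]4(CS3(=O)=O)C5(C)C)[C@H]2COC(C)=O)cc1OCc1ccccc1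
A7 | alternative 3 | 5-substituted cyclohexane-1,3-dione carrying the tetrahydrofuran unit as its acetate | COc1ccc([C@@H]2OC[C@@H](CC3CC(=O)CC(=O)C3)[C@H]2COC(C)=O)cc1OCc1ccccc1
A8 | alternative 3 | N-[(E)-3-(4-benzyloxy-3-methoxyphenyl)prop-2-enoyl]camphorsultam | O=C(/C=C/c1ccc(OCc2ccccc2)c(OC)c1)N1[C@H]2C[C@@H]3CC[C@@]2(CS1(=O)=O)C3(C)C
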